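Readings and results were computed with made-up constants, and the scatter is random.

Per hour, the zeta run lost a fraction 0.281 h⁻¹ of its starting material. I read this pseudo-first-order constant from the last reading, 57.0% left at 2 h, with 3 equiv of partner present. The starting material meets the partner under the catalyst, and the target is wanted.

common to all: starting material 0.050 M; catalyst 10 mol%

| charge | partner | temperature | remark | time |
|---|---|---|---|---|
| zeta | 3 equiv | 50 °C | run made earlier |  |
| Tuesday's | 1.50 equiv | 50 °C |  | 20 h |
| Sunday's | 1.50 equiv | 75 °C |  | 20 h |
| Thursday's | 1.50 equiv | 25 °C |  | 20 h |

- zeta (time / min: target / %, starting material / %): 10.0: 3.6, 94.9; 20.0: 8.2, 91.1; 50.0: 15.1, 77.9; 120: 30.5, 57.0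

(each reading ± 0.5 percentage points)

- on the list of suspects stand: starting material + partner <-> isomer of the product; partner -> decomposed reagent; starting material + partner -> uncatalysed product; starting material + partner <-> target; target + catalyst <-> isomer of the product + catalyst
- the earlier runs do not show what temperature does; that part of a forecast is a guess

- which flask leads in amount of target, in percent of the starting material charged ("all alike" within 1.5 percentage points) (Tuesday's / Sunday's / Thursday's / all alike)
- how much target is there at the end, in percent of the starting material charged: Tuesday's
- how much target is there at the end, in percent of the starting material charged: Sunday's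
- how much target is there at the end, in percent of the starting material charged: Thursday's

I took the constant as proportional to the partner. On the way to half conversion a flask charged with 1.50 equiv holds on average 1.25 equiv, so at 50 °C the half-time, meaning the time to half conversion of the starting material, came to 5.92 h.

For temperature I used the bench rule that a rate doubles every 10 degrees. The step between the flasks is 2.50 doublings, or 0.753 decades, which put Sunday's half-time at 1.05 h. In decades, the asked time lay 0.529 past the half-time in Tuesday's and 1.28 past it in Sunday's. In Thursday's it fell 0.224 short.

The rule had a border. The last zeta reading lay 1.00 decade below the asked time, and the readings showed no partner. Of the partner charged in the new flasks, a third was spare over what the starting material needs, so my half-times spoke for conversion as long as other losses of partner stayed inside that third. I committed to the half-times and to no target figure.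

The forecast named Sunday's as leader, with 52% for Tuesday's, 58% for Sunday's and 23% for Thursday's. Of the hot flask it said that “selectivity, reagent decomposition and isomerisation may cost target”.

The simulation put Tuesday's in the lead, with 42.5% of target in Tuesday's, 22.1% in Sunday's and 20.7% in Thursday's.

    starting material + partner ⇌ isomer of the product (K = 122 M⁻¹, k = 1.67 × 10⁻⁴ M⁻¹ s⁻¹, Ea = 79.0 kJ mol⁻¹, ΔH = −12.0 kJ mol⁻¹)
    partner → decomposed reagent (k = 1.07 × 10⁻⁵ s⁻¹, Ea = 100 kJ mol⁻¹)
    starting material + partner → uncatalysed product (k = 4.24 × 10⁻⁶ M⁻¹ s⁻¹, Ea = 94.0 kJ mol⁻¹)
    starting material + partner ⇌ target (K = 165 M⁻¹, k = 4.25 × 10⁻⁴ M⁻¹ s⁻¹, Ea = 67.0 kJ mol⁻¹, ΔH = −1.00 kJ mol⁻¹)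
    target + catalyst ⇌ isomer of the product + catalyst, rate k5*[catalyst]*[target] forward; the back reaction follows from the equilibrium constant (k = 0.00201 M⁻¹ s⁻¹, Ea = 75.0 kJ mol⁻¹)
    (constants at 50 °C)

Half conversion came at 6.41 h in Tuesday's, against my 5.92 h, and at 1.24 h in Sunday's, against my 1.05 h. But in Sunday's, half of the decomposition's turnover up to 20 h was done by 1.21 h, about the half-time itself, so the partner's own loss ran on the same clock. With that decomposition struck out, Sunday's holds 55.7% of target in place of 22.1%, at most the largest single effect. As it stood, Sunday's ended with 1.32% of the partner charge, by then the limiting reagent, and 64.6% of the starting material in the flask.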